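**Plan**

1. Numbering: phenanthrene locants throughout. Ring A = C4b–C8a, ring B = C4a/C4b/C8a/C9/C10/C10a, ring C = C1–C4/C4a/C10a, ring D = oxazolidine (O on C4, aminal carbon, N on C3), ring E = pyrrolidine.
2. Retrosynthesis: cut the two O‑benzyl bonds, then the aminal C–O and C–N bonds of rings D and E (back to an N–H amine with a 4,4‑diethoxybutyl chain and a C4 tertiary alcohol), then C4–CH3 (back to a 3‑amino‑2‑methoxyphenanthrene‑1,4‑dione), then C1–C10a of ring C, and last C3–N and C4–C4a (amine and naphthyllithium on dimethyl squarate).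
3. Enabling feature: C1(=O), C2(OCH3), C3(N) and C4(O) of ring C are four contiguous heteroatom‑bearing carbons, i.e. the four carbons of squaric acid, and C4a/C10a are an ortho pair of the ring B arene, so ring C is a squarate annulated onto a naphthalene.
4. Forward: rings A/B are built as a 1‑bromonaphthalene (Friedel–Crafts closure of an aryl acetoacetate), ring C by cyclobutenone‑to‑quinone ring expansion, rings E and D together in one acid‑mediated N,O‑acetal closure; debenzylation then lets ring B settle as the C9 ketone.
5. Stereochemistry: C4 is formed racemic by methyllithium addition and the R enantiomer is taken by chromatography on a chiral phase; the aminal carbon (S) is set from C4 under thermodynamic control, the pyrrolidine carbon settling anti to the C4 methyl.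

Key step: step 8

Remark: the target is the C9‑keto/C10‑methylene tautomer of an 8,9‑naphthalenediol; it is assumed that this tautomer (peri hydrogen bond O8–H···O=C9, C4a=C10a conjugated with C1=O, relief of bay strain at C4) is the stable form and is reached spontaneously after debenzylation.

**Route**

Step 1
Reactants: 1 2-(2-bromo-5-methoxyphenyl)acetic acid
Product: 3 methyl 4-(2-bromo-5-methoxyphenyl)-3-oxobutanoate, via acyl Meldrum's acid 2 (not isolated)
Conditions: Meldrum's acid, DCC, DMAP, CH2Cl2, 0 °C → rt; then MeOH, reflux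
Reagents that add atoms: Meldrum's acid (2,2-dimethyl-1,3-dioxane-4,6-dione), CC1(C)OC(=O)CC(=O)O1; methanol, CO
Why: DCC/DMAP C‑acylates Meldrum's acid and boiling methanol opens the adduct with loss of acetone and CO2 (Oikawa–Yonemitsu β‑keto ester synthesis), a routine homologation of arylacetic acids that leaves the aryl bromide untouched.

Step 2
Reactants: 3 methyl 4-(2-bromo-5-methoxyphenyl)-3-oxobutanoate
Product: 4 5-bromo-8-methoxynaphthalene-1,3-diol
Conditions: conc. H2SO4, 0 °C → rt; ice
Reagents that add atoms: none
Why: The ester carbonyl acylates the only free position ortho to the side chain, which is also ortho to the methoxy group (intramolecular Friedel–Crafts acylation, six‑membered ring), and the cyclic 1,3‑diketone enolises to the naphthalene‑1,3‑diol, the classical route from 4‑aryl‑3‑oxobutanoates to naphthoresorcinols.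

Step 3
Reactants: 4 5-bromo-8-methoxynaphthalene-1,3-diol
Product: 5 5-bromonaphthalene-1,3,8-triol
Conditions: BBr3, CH2Cl2, −78 °C → rt; H2O (under Ar)
Reagents that add atoms: none
Why: BBr3 cleaves the aryl methyl ether (Lewis acid dealkylation) so that the oxygen destined for C9 can later carry a group removable under neutral conditions; the air‑sensitive triol is used at once.

Step 4
Reactants: 5 5-bromonaphthalene-1,3,8-triol
Product: 6 4-bromo-6-methoxynaphthalene-1,8-diol
Conditions: HCl (g) in MeOH, 0 °C → rt
Reagents that add atoms: methanol, CO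
Why: Only the β‑hydroxyl at C3 is a vinylogous acid in the favoured keto tautomer (C1 carbonyl conjugated with the ring and hydrogen‑bonded to the peri hydroxyl), so acid‑catalysed Fischer‑type etherification methylates it selectively, as in 1,3‑dihydroxynaphthalenes.

Step 5
Reactants: 6 4-bromo-6-methoxynaphthalene-1,8-diol
Product: 7 4,5-bis(benzyloxy)-1-bromo-7-methoxynaphthalene
Conditions: BnBr, K2CO3, DMF, 60 °C
Reagents that add atoms: benzyl bromide, BrCc1ccccc1
Why: Williamson etherification of both peri phenols, the second (hydrogen‑bonded) one needing the excess reagent and warming.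

Step 6
Reactants: 7 4,5-bis(benzyloxy)-1-bromo-7-methoxynaphthalene; 8 dimethyl squarate (3,4-dimethoxycyclobut-3-ene-1,2-dione)
Product: 10 rac-4-[4,5-bis(benzyloxy)-7-methoxynaphthalen-1-yl]-4-hydroxy-2,3-dimethoxycyclobut-2-en-1-one, via naphthyllithium 9 (not isolated)
Conditions: n-BuLi, THF, −78 °C; cannulate into 8, THF, −78 °C; NH4Cl (aq)
Reagents that add atoms: none
Why: Bromine–lithium exchange outruns any deprotonation at −78 °C and the aryllithium adds once to a carbonyl of the symmetrical squarate (standard 1,2‑addition to dialkyl squarates), so no regiochemical question arises and the racemic carbinol centre is lost later.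

Step 7
Reactants: 10 rac-4-[4,5-bis(benzyloxy)-7-methoxynaphthalen-1-yl]-4-hydroxy-2,3-dimethoxycyclobut-2-en-1-one; 11 4,4-diethoxybutan-1-amine
Product: 12 rac-4-[4,5-bis(benzyloxy)-7-methoxynaphthalen-1-yl]-3-[(4,4-diethoxybutyl)amino]-4-hydroxy-2-methoxycyclobut-2-en-1-one
Conditions: MeOH, rt
Reagents that add atoms: none
Why: The C3 methoxy is the β‑substituent of the cyclobutenone vinylogous ester and is exchanged by the primary amine through conjugate addition–elimination (the squaramide‑forming reaction), whereas the α‑methoxy cannot leave, which places nitrogen next to the carbinol carbon without ambiguity.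

Step 8
Reactants: 12 rac-4-[4,5-bis(benzyloxy)-7-methoxynaphthalen-1-yl]-3-[(4,4-diethoxybutyl)amino]-4-hydroxy-2-methoxycyclobut-2-en-1-one
Product: 15 8,9-bis(benzyloxy)-3-[(4,4-diethoxybutyl)amino]-2,6-dimethoxyphenanthrene-1,4-dione, via vinylketene 13 (not isolated), via hydroquinone 14 (not isolated)
Conditions: p-xylene, 138 °C (Ar); then Ag2O, rt
Reagents that add atoms: none
Why: Heating breaks the bond between the carbonyl carbon and the carbinol carbon of the four‑membered ring in a conrotatory four‑electron opening, the hydroxyl turning outward as donors do, so that vinylketene 13 holds the naphthyl group cis to the ketene carbon. Six‑electron electrocyclisation then joins the ketene carbon to C2 of the naphthalene (the C1–C10a bond) and closes ring C as a six‑membered ring; tautomerisation gives hydroquinone 14, which Ag2O oxidises to the quinone. This is the Moore rearrangement of 4‑aryl‑4‑hydroxycyclobutenones to annulated quinones, which is also known with a 3‑amino substituent. No stereocentre is formed and the carbinol centre of 12 disappears. The selectivity needed is regiochemical: closure can only reach naphthalene C2 because the other neighbour of the attachment carbon is the ring‑fusion carbon, and the order O, OCH3, N, O around ring C was fixed in step 7. The N–H amine, the acetal and the benzyl ethers are spectators under the neutral thermal conditions.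

Step 9
Reactants: 15 8,9-bis(benzyloxy)-3-[(4,4-diethoxybutyl)amino]-2,6-dimethoxyphenanthrene-1,4-dione
Product: 16 rac-8,9-bis(benzyloxy)-3-[(4,4-diethoxybutyl)amino]-4-hydroxy-2,6-dimethoxy-4-methylphenanthren-1(4H)-one
Conditions: MeLi (2.5 equiv), THF, −78 °C; NH4Cl (aq)
Reagents that add atoms: methyllithium, [Li]C
Why: The first equivalent removes the N–H proton and turns the C1 carbonyl into an unreactive vinylogous amidate, so the second adds 1,2 to the C4 carbonyl next to the nitrogen‑bearing carbon (quinone‑to‑quinol addition of an organolithium), methyl being small enough for the bay region; there is no facial bias and the carbinol is racemic.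

Step 10
Reactants: 16 rac-8,9-bis(benzyloxy)-3-[(4,4-diethoxybutyl)amino]-4-hydroxy-2,6-dimethoxy-4-methylphenanthren-1(4H)-one
Product: 17 (4R)-8,9-bis(benzyloxy)-3-[(4,4-diethoxybutyl)amino]-4-hydroxy-2,6-dimethoxy-4-methylphenanthren-1(4H)-one
Conditions: preparative HPLC, amylose tris(3,5-dimethylphenylcarbamate) on silica, hexane/i-PrOH
Reagents that add atoms: none
Why: Chromatographic resolution on a polysaccharide carbamate phase should separate the enantiomers of this rigid carbinol, which has hydrogen‑bond donor and acceptor sites next to the stereocentre; the R enantiomer is to be assigned by electronic circular dichroism against computation and carried on.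

Step 11
Reactants: 17 (4R)-8,9-bis(benzyloxy)-3-[(4,4-diethoxybutyl)amino]-4-hydroxy-2,6-dimethoxy-4-methylphenanthren-1(4H)-one
Product: 19 dibenzyl ether of the ring-B-aromatic form of the target (C4 R; aminal carbon S), via ethoxypyrrolidine 18 (not isolated)
Conditions: TsOH·H2O (cat.), CH2Cl2, 5 Å MS, rt
Reagents that add atoms: none
Why: Acid converts the acetal into an oxocarbenium ion that the N–H captures to close ring E, loss of the second ethanol gives an N‑acyliminium‑type ion, and the C4 hydroxyl closes ring D (acetal exchange/N‑acyliminium cyclisation); the aminal carbon equilibrates under these conditions to the less crowded isomer with the pyrrolidine carbon anti to the C4 methyl, which is the S configuration of the target.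

Step 12
Reactants: 19 dibenzyl ether of the ring-B-aromatic form of the target (C4 R; aminal carbon S)
Product: 21 target compound (C4 R; aminal carbon S), via naphthalenediol tautomer 20 (not isolated)
Conditions: H2 (1 atm), Pd/C, EtOAc, rt; filtration through silica under Ar
Reagents that add atoms: none
Why: Hydrogenolysis of aryl benzyl ethers over Pd/C is much faster than cleavage of the hindered tertiary benzylic C4–O bond or reduction of the push–pull enaminone, and the liberated 9‑naphthol tautomerises to the C9 ketone; neither stereocentre is touched.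

**Compound list**

1 | 2-(2-bromo-5-methoxyphenyl)acetic acid | COc1ccc(Br)c(CC(=O)O)c1 | starting material
2 | 5-[2-(2-bromo-5-methoxyphenyl)acetyl]-2,2-dimethyl-1,3-dioxane-4,6-dione (acyl Meldrum's acid, keto form drawn; not isolated) | COc1ccc(Br)c(CC(=O)C2C(=O)OC(C)(C)OC2=O)c1 | intermediate
3 | methyl 4-(2-bromo-5-methoxyphenyl)-3-oxobutanoate | COC(=O)CC(=O)Cc1cc(OC)ccc1Br | intermediate
4 | 5-bromo-8-methoxynaphthalene-1,3-diol | Oc1cc(O)c2c(OC)ccc(Br)c2c1 | intermediate
5 | 5-bromonaphthalene-1,3,8-triol | Oc1cc(O)c2c(O)ccc(Br)c2c1 | intermediate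
6 | 4-bromo-6-methoxynaphthalene-1,8-diol | COc1cc(O)c2c(O)ccc(Br)c2c1 | intermediate
7 | 4,5-bis(benzyloxy)-1-bromo-7-methoxynaphthalene | COc1cc(OCc2ccccc2)c2c(OCc3ccccc3)ccc(Br)c2c1 | intermediate
8 | dimethyl squarate (3,4-dimethoxycyclobut-3-ene-1,2-dione) | COC1=C(OC)C(=O)C1=O | starting material
9 | [4,5-bis(benzyloxy)-7-methoxynaphthalen-1-yl]lithium (not isolated) | [Li]c1ccc(OCc2ccccc2)c2c(OCc3ccccc3)cc(OC)cc12 | intermediate
10 | rac-4-[4,5-bis(benzyloxy)-7-methoxynaphthalen-1-yl]-4-hydroxy-2,3-dimethoxycyclobut-2-en-1-one | COC1=C(OC)C(O)(c2ccc(OCc3ccccc3)c3c(OCc4ccccc4)cc(OC)cc23)C1=O | intermediate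
11 | 4,4-diethoxybutan-1-amine | CCOC(CCCN)OCC | starting material
12 | rac-4-[4,5-bis(benzyloxy)-7-methoxynaphthalen-1-yl]-3-[(4,4-diethoxybutyl)amino]-4-hydroxy-2-methoxycyclobut-2-en-1-one | COC1=C(NCCCC(OCC)OCC)C(O)(c2ccc(OCc3ccccc3)c3c(OCc4ccccc4)cc(OC)cc23)C1=O | intermediate
13 | (3Z)-4-[4,5-bis(benzyloxy)-7-methoxynaphthalen-1-yl]-3-[(4,4-diethoxybutyl)amino]-4-hydroxy-2-methoxybuta-1,3-dien-1-one (vinylketene, naphthyl cis to the ketene carbon; not isolated) | COC(=C=O)/C(NCCCC(OCC)OCC)=C(/O)c1ccc(OCc2ccccc2)c2c(OCc3ccccc3)cc(OC)cc12 | intermediate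
14 | 8,9-bis(benzyloxy)-3-[(4,4-diethoxybutyl)amino]-2,6-dimethoxyphenanthrene-1,4-diol (not isolated) | COc1c(NCCCC(OCC)OCC)c(O)c2c(cc(OCc3ccccc3)c3c(OCc4ccccc4)cc(OC)cc23)c1O | intermediate
15 | 8,9-bis(benzyloxy)-3-[(4,4-diethoxybutyl)amino]-2,6-dimethoxyphenanthrene-1,4-dione | COC1=C(NCCCC(OCC)OCC)C(=O)c2c(cc(OCc3ccccc3)c3c(OCc4ccccc4)cc(OC)cc23)C1=O | intermediate
16 | rac-8,9-bis(benzyloxy)-3-[(4,4-diethoxybutyl)amino]-4-hydroxy-2,6-dimethoxy-4-methylphenanthren-1(4H)-one | COC1=C(NCCCC(OCC)OCC)C(C)(O)c2c(cc(OCc3ccccc3)c3c(OCc4ccccc4)cc(OC)cc23)C1=O | intermediate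
17 | (4R)-8,9-bis(benzyloxy)-3-[(4,4-diethoxybutyl)amino]-4-hydroxy-2,6-dimethoxy-4-methylphenanthren-1(4H)-one | COC1=C(NCCCC(OCC)OCC)[C@](C)(O)c2c(cc(OCc3ccccc3)c3c(OCc4ccccc4)cc(OC)cc23)C1=O | intermediate
18 | (4R)-8,9-bis(benzyloxy)-3-(2-ethoxypyrrolidin-1-yl)-4-hydroxy-2,6-dimethoxy-4-methylphenanthren-1(4H)-one (both epimers at the ethoxy-bearing carbon; not isolated) | COC1=C(N2CCCC2OCC)[C@](C)(O)c2c(cc(OCc3ccccc3)c3c(OCc4ccccc4)cc(OC)cc23)C1=O | intermediate
19 | 8,9-bis(benzyloxy)-2,6-dimethoxy-4-methylphenanthren-1(4H)-one whose C4 oxygen and C3 nitrogen are joined through C2 and N1 of a pyrrolidine (rings D and E closed); C4 R, aminal carbon S, aminal H cis to the C4 methyl | COC1=C2N3CCC[C@@H]3O[C@]2(C)c2c(cc(OCc3ccccc3)c3c(OCc4ccccc4)cc(OC)cc23)C1=O | intermediate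
20 | 8,9-dihydroxy analogue of 19 (ring B aromatic tautomer of the target; C4 R, aminal carbon S; not isolated) | COC1=C2N3CCC[C@@H]3O[C@]2(C)c2c(cc(O)c3c(O)cc(OC)cc23)C1=O | intermediate
21 | 8-hydroxy-2,6-dimethoxy-4-methyl-4,10-dihydrophenanthrene-1,9-dione whose C4 oxygen and C3 nitrogen are joined through C2 and N1 of a pyrrolidine (oxazolidine ring D fused to pyrrolidine ring E); C4 R, aminal carbon S | COC1=C2N3CCC[C@@H]3O[C@]2(C)C2=C(CC(=O)c3c(O)cc(OC)cc32)C1=O | target

**Step count and risks**

Total steps: 12. Longest linear sequence: 12 steps (1 → 21); 8 and 11 are bought and enter at steps 6 and 7.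

Steps most likely to fail:

Step 9. The methyl addition may lose site control or stall: after N–H deprotonation the lithium amidate may be too electron‑rich or too poorly soluble to accept a second equivalent, and electron transfer to the quinone or attack at the unhindered C1 carbonyl may take over. The fallback sets out from 15 and comes back at 19. It closes ring E before the methyl group is introduced, so that no acidic N–H is present. Acid‑catalysed acetal exchange (TsOH cat., CH2Cl2, molecular sieves) ties nitrogen and chain together as 8,9-bis(benzyloxy)-3-(2-ethoxypyrrolidin-1-yl)-2,6-dimethoxyphenanthrene-1,4-dione F1. One equivalent of MeLi in THF at −78 °C then adds to the C4 carbonyl of this tertiary enaminone to give the carbinol 8,9-bis(benzyloxy)-3-(2-ethoxypyrrolidin-1-yl)-4-hydroxy-2,6-dimethoxy-4-methylphenanthren-1(4H)-one F2. TsOH ionises the N,O‑acetal and the C4 hydroxyl closes ring D to give racemic 19 F3, which is resolved on the chiral phase of step 10 to give 19.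

Step 8. The ketene may be diverted: if the hydroxyl turns inward or adds to the ketene, a furanone forms instead of ring C, and the slower ring opening of the N–H vinylogous amide gives decomposition time to compete. The fallback sets out from 12 and comes back at 15. The tertiary hydroxyl is capped with Me3SiCl/Et3N/DMAP to give the 4-(trimethylsilyloxy)cyclobutenone F4. Thermolysis in p‑xylene then can only lead to the arene and gives 8,9-bis(benzyloxy)-3-[(4,4-diethoxybutyl)amino]-2,6-dimethoxy-4-(trimethylsilyloxy)phenanthren-1-ol F5. KF in MeOH followed by Ag2O removes the silyl group and oxidises to 15.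

Step 7. The basic amine may open the hydroxycyclobutenone ring in competition with exchange of the methoxy group. The fallback sets out from 8 and 11 and comes back at 12. It forms the C–N bond before the C–C bond: 8 and 11 in MeOH at rt give the squaramide ester 3-[(4,4-diethoxybutyl)amino]-4-methoxycyclobut-3-ene-1,2-dione F6. Its N–H is removed with LiN(SiMe3)2 in THF at −78 °C, and naphthyllithium 9 (from 7 as in step 6) adds to the carbonyl next to the nitrogen‑bearing carbon, the vinylogous ester carbonyl, the other being deactivated as a vinylogous amide. NH4Cl quench gives 12.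

**Further compounds**

F1 | step 9 | rac-8,9-bis(benzyloxy)-3-(2-ethoxypyrrolidin-1-yl)-2,6-dimethoxyphenanthrene-1,4-dione | COC1=C(N2CCCC2OCC)C(=O)c2c(cc(OCc3ccccc3)c3c(OCc4ccccc4)cc(OC)cc23)C1=O
F2 | step 9 | 8,9-bis(benzyloxy)-3-(2-ethoxypyrrolidin-1-yl)-4-hydroxy-2,6-dimethoxy-4-methylphenanthren-1(4H)-one (racemic, both epimers) | COC1=C(N2CCCC2OCC)C(C)(O)c2c(cc(OCc3ccccc3)c3c(OCc4ccccc4)cc(OC)cc23)C1=O
F3 | step 9 | racemic 19 (19 together with its mirror image) | COC1=C2N3CCC[C@@H]3O[C@]2(C)c2c(cc(OCc3ccccc3)c3c(OCc4ccccc4)cc(OC)cc23)C1=O.COC1=C2N3CCC[C@H]3O[C@@]2(C)c2c(cc(OCc3ccccc3)c3c(OCc4ccccc4)cc(OC)cc23)C1=O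
F4 | step 8 | rac-4-[4,5-bis(benzyloxy)-7-methoxynaphthalen-1-yl]-3-[(4,4-diethoxybutyl)amino]-2-methoxy-4-(trimethylsilyloxy)cyclobut-2-en-1-one | COC1=C(NCCCC(OCC)OCC)C(O[Si](C)(C)C)(c2ccc(OCc3ccccc3)c3c(OCc4ccccc4)cc(OC)cc23)C1=O
F5 | step 8 | 8,9-bis(benzyloxy)-3-[(4,4-diethoxybutyl)amino]-2,6-dimethoxy-4-(trimethylsilyloxy)phenanthren-1-ol | COc1c(NCCCC(OCC)OCC)c(O[Si](C)(C)C)c2c(cc(OCc3ccccc3)c3c(OCc4ccccc4)cc(OC)cc23)c1O
F6 | step 7 | 3-[(4,4-diethoxybutyl)amino]-4-methoxycyclobut-3-ene-1,2-dione | COC1=C(NCCCC(OCC)OCC)C(=O)C1=O
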